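The runs come from a simulation for an exercise; scatter was added.

In a closed, stirred vessel at constant temperature, starting material and partner join reversibly to the open intermediate. This splits reversibly into product and by-product, while capture agent takes some of it away as trapped intermediate.

| flask | starting material | partner | capture agent | remark | time |
|---|---|---|---|---|---|
| alder | 0.078 M | 0.50 equiv | 1.56 mM | the very flask that is asked about, followed so far |  |
| elm | 0.078 M | 0.50 equiv | 3.1 mM | run made earlier |  |
| flask | 0.078 M | 0.500 equiv | 1.56 mM |  | 15 d |

| run | time / d | product / % | open intermediate / % |
|---|---|---|---|
| alder | 0.417 | 10.9 | 7.3 |
| alder | 1.04 | 22.1 | 6.3 |
| alder | 2.08 | 30.3 | 9.0 |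
| alder | 3.00 | 33.3 | 8.8 |
| elm | 2.50 | 32.3 | 8.4 |
| elm | 5.00 | 33.4 | 9.8 |
| elm | 8.00 | 31.4 | 7.9 |
| elm | 10.0 | 32.9 | 9.3 |

(readings scatter by 1 percentage point)

- steps thought possible: open intermediate <-> product + by-product; open intermediate + capture agent -> trapped intermediate; starting material + partner <-> open intermediate
- the reaction counts as stopped when no species that holds the starting material changes by six tenths of a point or more over the second half of the time

- which holds at 15 d: what has brought the reaction to rest, or that it has not come to rest (it is still moving / forward and back rates have come level / the partner has run out first / all of the starting material has reacted)
- amount of product at 15 d, in percent of the starting material charged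
- amount of open intermediate at 15 d, in percent of the starting material charged

I read the elm table first, row by row. Its product wanders between 31.4% and 33.4% with no trend, which the scatter of 1 percentage point allows, and its open intermediate does the same. So elm reads as a flask at rest, with mean readings of 32.5% product and 8.85% open intermediate. Even with elm's whole capture charge counted, partner equal to 4.68% of the starting material charged remains, so by these readings elm's partner has not run out.

Each product comes with one by-product, so I use K, the concentration of product times that of by-product over that of open intermediate, which reads 0.0931 M in elm.

Now the alder rows: product climbs and by 3.00 d stands at 33.3%, near elm's level, so 15 d is ample. Alder differs by its smaller capture charge, and I treat that as a correction. Suppose the capture agent is used up in both flasks and the total consumed stands as in elm, so alder has 1.97% of the starting material more to share between product and open intermediate. By K, a small gain in product brings a gain in open intermediate 54.5% as large, so product gains 1.3 points. My reckoning is a flask at rest with 33.8% product and 9.56% open intermediate.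

The forecast says forward and back rates have come level, with product 33.6% (32.4% to 35%) and open intermediate 9.4% (8.4% to 10.4%), since “the flask rests at equilibrium, slightly above elm”, its product lying 0.20 points below mine.

Alder gives: forward and back rates have come level, with product 33.4% and open intermediate 9.57%.

    open intermediate ⇌ product + by-product (K = 0.0910 M, k = 0.250 h⁻¹)
    open intermediate + capture agent → trapped intermediate (k = 0.300 L mol⁻¹ h⁻¹)
    starting material + partner ⇌ open intermediate (K = 37.0 L mol⁻¹, k = 0.660 L mol⁻¹ h⁻¹)

Alder's own K is 0.0910 M. Alder's conversion of starting material ends at 44.1%, and in the run without the partner running short it reaches 82.2%, so the running short of partner, with 12% of its charge left at 15.0 d, is the main reason. A neighbour of alder with 0.850 equiv of partner ends with 18.4% open intermediate, which K turns into 46.8% product, and that neighbour holds 46.3%.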